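**Retrosynthetic overview**

- The strategy rests on the 5,6-dihydro-2H-pyran-2-one ring (O1, C2–C6; side chain C1'–C8' outward from C6) and its single ring stereocentre C6: the ring is the oxidised [4+2] adduct of a 1-oxygenated butadiene (C2–C5) and an aldehyde carbon (C6).
- Lactone ⇒ cis-2-methoxy-6-alkynyl-5,6-dihydro-2H-pyran ⇒ (E)-1-methoxybutadiene + side-chain ynal (formyl carbon = C6, alkyne = C1'≡C2', C4'–OTBS, C6'–OAc), joined by a catalytic asymmetric hetero-Diels–Alder reaction.
- Ynal ⇒ C5'–C6' by opening an epoxide with the 2-styryl-1,3-dithiane anion, C6' by CBS reduction of the derived enone, C2'–C3' by acetylide opening of (R)-epichlorohydrin, which supplies C4'.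
- Only one ring is formed (step 12). Afterwards the alkyne is trans-reduced to (E)-C1'=C2', the acetal carbon C2 is oxidised to the lactone carbonyl, and C4'–OH is freed.

Key step: step 12

Assumption: the chromium catalyst built on (1S,2R)-1-aminoindan-2-ol is taken to give the 6S adduct, by analogy with the facial sense of this catalyst family with simple aldehydes; the sense is checked on the first run and the (1R,2S) catalyst is used instead if it proves opposite.

Catalyst of step 12: CrCl(C27H29NO2), the chloride of trivalent chromium carrying the doubly deprotonated Schiff base of (1S,2R)-1-aminoindan-2-ol and 3-(1-adamantyl)-2-hydroxy-5-methylbenzaldehyde.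

**Route**

Step 1
Reactants: 1 propargyl alcohol
Product: 2 1-methoxy-4-[(prop-2-yn-1-yloxy)methyl]benzene (4-methoxybenzyl propargyl ether)
Conditions: NaH, 4-methoxybenzyl chloride, Bu4NI (cat.), THF, 0 °C → rt
Reagents that add atoms: 4-methoxybenzyl chloride, COc1ccc(CCl)cc1
Why: Williamson etherification of the primary alkoxide with a reactive benzylic chloride should proceed cleanly, and the terminal alkyne C–H is not touched by the alkoxide.

Step 2
Reactants: 2 4-methoxybenzyl propargyl ether; 3 (R)-epichlorohydrin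
Product: 5 (2R)-1-chloro-6-[(4-methoxybenzyl)oxy]hex-4-yn-2-ol, via lithium acetylide 4 (not isolated)
Conditions: n-BuLi, THF, −78 °C; BF3·OEt2; then 3, −78 °C; aqueous work-up
Reagents that add atoms: none
Why: In this Yamaguchi–Hirao alkynylation the alkynyl trifluoroborate formed from 4 should open the BF3-activated epoxide only at its unsubstituted carbon, forming C2'–C3' and leaving the C–Cl bond and the stereocentre (the future C4') untouched.

Step 3
Reactants: 5 (2R)-1-chloro-6-[(4-methoxybenzyl)oxy]hex-4-yn-2-ol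
Product: 6 (2R)-2-{4-[(4-methoxybenzyl)oxy]but-2-yn-1-yl}oxirane
Conditions: K2CO3, MeOH, rt
Reagents that add atoms: none
Why: Intramolecular Williamson closure of the chlorohydrin alkoxide (3-exo-tet) should give the terminal epoxide, and the carbinol carbon keeps its configuration because only the CH2Cl carbon is substituted.

Step 4
Reactants: 7 (E)-cinnamaldehyde; 8 propane-1,3-dithiol
Product: 9 2-[(E)-2-phenylethenyl]-1,3-dithiane
Conditions: BF3·OEt2 (10 mol%), CH2Cl2, 0 °C → rt
Reagents that add atoms: none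
Why: Lewis acid-catalysed dithioacetalisation of the enal should give the six-membered dithiane, the thermodynamically favoured 1,2-adduct, with the E-alkene unchanged.

Step 5
Reactants: 9 2-[(E)-2-phenylethenyl]-1,3-dithiane; 6 (2R)-2-{4-[(4-methoxybenzyl)oxy]but-2-yn-1-yl}oxirane
Product: 11 (2R)-6-[(4-methoxybenzyl)oxy]-1-{2-[(E)-2-phenylethenyl]-1,3-dithian-2-yl}hex-4-yn-2-ol, via 2-lithio-2-styryl-1,3-dithiane 10 (not isolated)
Conditions: n-BuLi, THF, −78 → −30 °C; then 6, −78 → −20 °C; H2O
Reagents that add atoms: none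
Why: In this Corey–Seebach umpolung alkylation the lithiated dithiane should attack through its sulfur-bearing α-carbon at the terminal epoxide carbon (SN2), forming C5'–C6' without touching C4'.

Step 6
Reactants: 11 (2R)-6-[(4-methoxybenzyl)oxy]-1-{2-[(E)-2-phenylethenyl]-1,3-dithian-2-yl}hex-4-yn-2-ol
Product: 12 tert-butyldimethylsilyl ether of 11 (C4'–OTBS, configuration unchanged)
Conditions: TBSOTf, 2,6-lutidine, CH2Cl2, −78 → 0 °C
Reagents that add atoms: tert-butyldimethylsilyl trifluoromethanesulfonate, CC(C)(C)[Si](C)(C)OS(=O)(=O)C(F)(F)F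
Why: Silylation with the silyl triflate and a hindered base should protect the secondary alcohol next to the quaternary dithiane carbon without affecting the benzyl ether or the dithiane.

Step 7
Reactants: 12 tert-butyldimethylsilyl ether of 11
Product: 13 (1E,5R)-5-[(tert-butyldimethylsilyl)oxy]-9-[(4-methoxybenzyl)oxy]-1-phenylnon-1-en-7-yn-3-one
Conditions: MeI, CaCO3, MeCN/H2O (9:1), 45 °C
Reagents that add atoms: water, O
Why: S-Methylation followed by hydrolysis (alkylative dithioacetal cleavage) under carbonate buffering should release the conjugated enone without harming the alkyne, the silyl ether or the benzyl ether.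

Step 8
Reactants: 13 (1E,5R)-5-[(tert-butyldimethylsilyl)oxy]-9-[(4-methoxybenzyl)oxy]-1-phenylnon-1-en-7-yn-3-one
Product: 14 (1E,3S,5R)-5-[(tert-butyldimethylsilyl)oxy]-9-[(4-methoxybenzyl)oxy]-1-phenylnon-1-en-7-yn-3-ol
Conditions: (R)-2-methyl-CBS-oxazaborolidine (0.5 equiv), catecholborane, toluene, −78 °C; aqueous work-up
Reagents that add atoms: none
Why: In this Corey–Bakshi–Shibata reduction the (R)-oxazaborolidine should deliver hydride under reagent control, with the styryl group as the large substituent, to set C6' as S, while catecholborane at −78 °C should leave the alkyne alone.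

Step 9
Reactants: 14 (1E,3S,5R)-5-[(tert-butyldimethylsilyl)oxy]-9-[(4-methoxybenzyl)oxy]-1-phenylnon-1-en-7-yn-3-ol
Product: 15 (1E,3S,5R)-5-[(tert-butyldimethylsilyl)oxy]-9-[(4-methoxybenzyl)oxy]-1-phenylnon-1-en-7-yn-3-yl acetate
Conditions: Ac2O, pyridine, DMAP (cat.), CH2Cl2, 0 °C → rt
Reagents that add atoms: acetic anhydride, CC(=O)OC(C)=O
Why: DMAP-catalysed acylation of the only free hydroxyl should install the C6' acetate with retention, since the C–O bond is not broken.

Step 10
Reactants: 15 (1E,3S,5R)-5-[(tert-butyldimethylsilyl)oxy]-9-[(4-methoxybenzyl)oxy]-1-phenylnon-1-en-7-yn-3-yl acetate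
Product: 16 (1E,3S,5R)-5-[(tert-butyldimethylsilyl)oxy]-9-hydroxy-1-phenylnon-1-en-7-yn-3-yl acetate
Conditions: 2,3-dichloro-5,6-dicyano-1,4-benzoquinone (DDQ), CH2Cl2/pH 7 buffer (10:1), 0 °C → rt
Reagents that add atoms: none
Why: Oxidative cleavage of the 4-methoxybenzyl ether by DDQ, through hydride abstraction at the electron-rich benzylic position, should free the propargylic alcohol while acetate, silyl ether and styrene stay intact.

Step 11
Reactants: 16 (1E,3S,5R)-5-[(tert-butyldimethylsilyl)oxy]-9-hydroxy-1-phenylnon-1-en-7-yn-3-yl acetate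
Product: 17 (1E,3S,5R)-5-[(tert-butyldimethylsilyl)oxy]-9-oxo-1-phenylnon-1-en-7-yn-3-yl acetate (the side-chain ynal)
Conditions: Dess–Martin periodinane, CH2Cl2, 0 °C → rt; used at once
Reagents that add atoms: none
Why: Dess–Martin oxidation of a primary propargylic alcohol should stop at the ynal under neutral, non-nucleophilic conditions that spare this conjugate acceptor.

Step 12
Reactants: 17 side-chain ynal; 18 (E)-1-methoxybuta-1,3-diene
Product: 19 (1E,3S,5R)-5-[(tert-butyldimethylsilyl)oxy]-9-[(2S,6R)-6-methoxy-3,6-dihydro-2H-pyran-2-yl]-1-phenylnon-1-en-7-yn-3-yl acetate (cis acetal; lactone numbering 2R,6S)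
Conditions: 18 (3 equiv), CrCl(C27H29NO2) (5 mol%), 4 Å molecular sieves, minimal tert-butyl methyl ether, rt, 24–48 h; chromatography on Et3N-deactivated silica
Reagents that add atoms: none
Why: The chromium centre binds the formyl oxygen of 17 and the diene adds through a concerted but asynchronous endo [4+2] transition state in which C5–C6 forms ahead of O1–C2; the closest known reaction is the chromium Schiff base-catalysed hetero-Diels–Alder reaction of 1-methoxybutadiene with aldehydes, conjugated ynals included. The six-membered dihydropyran ring is closed by the intermolecular cycloaddition itself, both ring bonds being made in the one step, so no separate cyclisation mode arises. C6 is set by the catalyst, whose ligand shields one face of the bound aldehyde, and C2 follows from the endo approach, which places the methoxy group cis to the alkynyl group and is erased when C2 is oxidised in step 15. The step needs facial selectivity at a formyl group, which is secured because C4' and C6' lie too far from the reacting carbon to compete with the ligand, and it needs chemoselectivity for C=O over C≡C, which is secured because only the chromium-bound carbonyl is activated towards the electron-rich diene. The linear alkynyl substituent keeps the aldehyde unhindered, and the acetate and silyl ether are spectators.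

Step 13
Reactants: 19 cis-2-methoxy-6-alkynyl-dihydropyran cycloadduct
Product: 21 (1E,3S,5R,7E)-5-[(tert-butyldimethylsilyl)oxy]-8-[(2S,6R)-6-methoxy-3,6-dihydro-2H-pyran-2-yl]-1-phenylocta-1,7-dien-3-yl acetate, via (Z)-alkenyltriethoxysilane 20 (not isolated)
Conditions: (EtO)3SiH, [Cp*Ru(MeCN)3]PF6 (5 mol%), CH2Cl2, 0 °C → rt; then AgF, THF/MeOH/H2O, rt, dark
Reagents that add atoms: none
Why: Ruthenium-catalysed trans-hydrosilylation of the internal alkyne followed by silver fluoride-mediated protodesilylation with retention should amount to a net trans reduction to (E)-C1'=C2'; either silane regioisomer gives the same alkene and the 1,2-disubstituted alkenes are not hydrosilylated.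

Step 14
Reactants: 21 (E)-alkenyl methyl acetal
Product: 22 (1E,3S,5R,7E)-5-[(tert-butyldimethylsilyl)oxy]-8-[(2S)-6-hydroxy-3,6-dihydro-2H-pyran-2-yl]-1-phenylocta-1,7-dien-3-yl acetate (lactol, mixture of anomers)
Conditions: pyridinium p-toluenesulfonate (cat.), acetone/H2O (4:1), rt
Reagents that add atoms: water, O
Why: Acid-catalysed hydrolysis of the allylic mixed acetal should pass through an allyl-stabilised oxocarbenium ion under conditions too mild to cleave the secondary silyl ether or ionise the allylic acetate.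

Step 15
Reactants: 22 lactol
Product: 23 (1E,3S,5R,7E)-5-[(tert-butyldimethylsilyl)oxy]-8-[(2S)-6-oxo-3,6-dihydro-2H-pyran-2-yl]-1-phenylocta-1,7-dien-3-yl acetate
Conditions: MnO2 (activated, excess), CH2Cl2, rt
Reagents that add atoms: none
Why: Manganese dioxide oxidation of the allylic lactol should give the α,β-unsaturated δ-lactone directly; this removes the C2 stereocentre and leaves C6 untouched.

Step 16
Reactants: 23 silyl-protected lactone
Product: 24 (6S)-6-[(1E,4R,6S,7E)-6-acetoxy-4-hydroxy-8-phenylocta-1,7-dien-1-yl]-5,6-dihydro-2H-pyran-2-one (target)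
Conditions: HF·pyridine, pyridine, THF, 0 °C → rt
Reagents that add atoms: none
Why: Fluoride-mediated desilylation in a buffered, weakly acidic medium should free C4'–OH without the 1,3-acyl migration or lactone opening that basic fluoride sources could cause.

**Compound list**

1 | propargyl alcohol | C#CCO | starting material
2 | 1-methoxy-4-[(prop-2-yn-1-yloxy)methyl]benzene | C#CCOCc1ccc(OC)cc1 | intermediate
3 | (R)-epichlorohydrin | ClC[C@H]1CO1 | starting material
4 | lithium acetylide of 2 | [Li]C#CCOCc1ccc(OC)cc1 | intermediate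
5 | (2R)-1-chloro-6-[(4-methoxybenzyl)oxy]hex-4-yn-2-ol | ClC[C@H](O)CC#CCOCc1ccc(OC)cc1 | intermediate
6 | (2R)-2-{4-[(4-methoxybenzyl)oxy]but-2-yn-1-yl}oxirane | COc1ccc(COCC#CC[C@@H]2CO2)cc1 | intermediate
7 | (E)-cinnamaldehyde | O=C/C=C/c1ccccc1 | starting material
8 | propane-1,3-dithiol | SCCCS | starting material
9 | 2-[(E)-2-phenylethenyl]-1,3-dithiane | C1CSC(/C=C/c2ccccc2)SC1 | intermediate
10 | 2-lithio-2-[(E)-2-phenylethenyl]-1,3-dithiane | [Li]C1(/C=C/c2ccccc2)SCCCS1 | intermediate
11 | (2R)-6-[(4-methoxybenzyl)oxy]-1-{2-[(E)-2-phenylethenyl]-1,3-dithian-2-yl}hex-4-yn-2-ol | COc1ccc(COCC#CC[C@@H](O)CC2(/C=C/c3ccccc3)SCCCS2)cc1 | intermediate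
12 | tert-butyl{[(2R)-6-[(4-methoxybenzyl)oxy]-1-{2-[(E)-2-phenylethenyl]-1,3-dithian-2-yl}hex-4-yn-2-yl]oxy}dimethylsilane | COc1ccc(COCC#CC[C@@H](O[Si](C)(C)C(C)(C)C)CC2(/C=C/c3ccccc3)SCCCS2)cc1 | intermediate
13 | (1E,5R)-5-[(tert-butyldimethylsilyl)oxy]-9-[(4-methoxybenzyl)oxy]-1-phenylnon-1-en-7-yn-3-one | COc1ccc(COCC#CC[C@@H](O[Si](C)(C)C(C)(C)C)CC(=O)/C=C/c2ccccc2)cc1 | intermediate
14 | (1E,3S,5R)-5-[(tert-butyldimethylsilyl)oxy]-9-[(4-methoxybenzyl)oxy]-1-phenylnon-1-en-7-yn-3-ol | COc1ccc(COCC#CC[C@@H](O[Si](C)(C)C(C)(C)C)C[C@H](O)/C=C/c2ccccc2)cc1 | intermediate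
15 | (1E,3S,5R)-5-[(tert-butyldimethylsilyl)oxy]-9-[(4-methoxybenzyl)oxy]-1-phenylnon-1-en-7-yn-3-yl acetate | COc1ccc(COCC#CC[C@@H](O[Si](C)(C)C(C)(C)C)C[C@H](OC(C)=O)/C=C/c2ccccc2)cc1 | intermediate
16 | (1E,3S,5R)-5-[(tert-butyldimethylsilyl)oxy]-9-hydroxy-1-phenylnon-1-en-7-yn-3-yl acetate | OCC#CC[C@@H](O[Si](C)(C)C(C)(C)C)C[C@H](OC(C)=O)/C=C/c1ccccc1 | intermediate
17 | (1E,3S,5R)-5-[(tert-butyldimethylsilyl)oxy]-9-oxo-1-phenylnon-1-en-7-yn-3-yl acetate | O=CC#CC[C@@H](O[Si](C)(C)C(C)(C)C)C[C@H](OC(C)=O)/C=C/c1ccccc1 | intermediate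
18 | (E)-1-methoxybuta-1,3-diene | CO/C=C/C=C | starting material
19 | (1E,3S,5R)-5-[(tert-butyldimethylsilyl)oxy]-9-[(2S,6R)-6-methoxy-3,6-dihydro-2H-pyran-2-yl]-1-phenylnon-1-en-7-yn-3-yl acetate | CC(=O)O[C@H](/C=C/c1ccccc1)C[C@H](O[Si](C)(C)C(C)(C)C)CC#C[C@@H]1CC=C[C@H](OC)O1 | intermediate
20 | (1E,3S,5S,7Z)-5-[(tert-butyldimethylsilyl)oxy]-8-[(2S,6R)-6-methoxy-3,6-dihydro-2H-pyran-2-yl]-1-phenyl-7-(triethoxysilyl)octa-1,7-dien-3-yl acetate (the 5S descriptor reflects the silicon substituent, not a change at C4') | CC(=O)O[C@H](/C=C/c1ccccc1)C[C@H](O[Si](C)(C)C(C)(C)C)C/C([Si](OCC)(OCC)OCC)=C/[C@@H]1CC=C[C@H](OC)O1 | intermediate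
21 | (1E,3S,5R,7E)-5-[(tert-butyldimethylsilyl)oxy]-8-[(2S,6R)-6-methoxy-3,6-dihydro-2H-pyran-2-yl]-1-phenylocta-1,7-dien-3-yl acetate | CC(=O)O[C@H](/C=C/c1ccccc1)C[C@H](O[Si](C)(C)C(C)(C)C)C/C=C/[C@@H]1CC=C[C@H](OC)O1 | intermediate
22 | (1E,3S,5R,7E)-5-[(tert-butyldimethylsilyl)oxy]-8-[(2S)-6-hydroxy-3,6-dihydro-2H-pyran-2-yl]-1-phenylocta-1,7-dien-3-yl acetate (anomer mixture) | CC(=O)O[C@H](/C=C/c1ccccc1)C[C@H](O[Si](C)(C)C(C)(C)C)C/C=C/[C@@H]1CC=CC(O)O1 | intermediate
23 | (1E,3S,5R,7E)-5-[(tert-butyldimethylsilyl)oxy]-8-[(2S)-6-oxo-3,6-dihydro-2H-pyran-2-yl]-1-phenylocta-1,7-dien-3-yl acetate | CC(=O)O[C@H](/C=C/c1ccccc1)C[C@H](O[Si](C)(C)C(C)(C)C)C/C=C/[C@@H]1CC=CC(=O)O1 | intermediate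
24 | (6S)-6-[(1E,4R,6S,7E)-6-acetoxy-4-hydroxy-8-phenylocta-1,7-dien-1-yl]-5,6-dihydro-2H-pyran-2-one | CC(=O)O[C@H](/C=C/c1ccccc1)C[C@H](O)C/C=C/[C@@H]1CC=CC(=O)O1 | target

**Step count and risks**

Total step count: 16. Longest linear sequence: 15 steps (1 to 24 through steps 1–3 and 5–16; step 4 is a one-step side branch).

Steps most likely to fail:

1. Step 12 (key cycloaddition). Facial discrimination by the catalyst may be incomplete for a ynal carrying a long functionalised chain, turnover may be slow, and the ynal may be lost to conjugate addition or oligomerisation before it cycloadds. Fallback, setting out from ynal 17 and returning at lactone 23: asymmetric allylboration of 17 with (−)-B-allyldiisopinocampheylborane (Et2O, −78 °C, non-oxidative aminoethanol work-up) should give the (9S)-homoallylic propargylic alcohol F1. Acylation with acryloyl chloride and Et3N should give the acrylate F2. Ring-closing metathesis with RuCl2(PCy3)2(=CHPh) (first-generation Grubbs catalyst) and Ti(OiPr)4 in refluxing CH2Cl2, conditions under which an internal alkyne is engaged far more slowly than the two terminal alkenes, should give the 6-alkynyl dihydropyranone F3. Trans-hydrosilylation as in step 13 should give the alkenylsilane F4, and AgF protodesilylation then gives 23.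

2. Step 13 (trans-hydrosilylation and protodesilylation). The cationic ruthenium may be sequestered by the phenyl ring or the ring alkene, it may ionise the allylic acetal or the allylic acetate, and the fluoride step may stall or begin to remove the silyl ether. Fallback, setting out from propargylic alcohol 16 and returning at lactone 23, with the E-alkene made before the ring: reduction of 16 with NaAlH2(OCH2CH2OMe)2 in THF at 0 °C (alkoxide-directed trans-hydroalumination, which also removes the acetate) should give the (2E)-allylic diol F5. Selective oxidation of the primary allylic alcohol with TEMPO/PhI(OAc)2 should give the hydroxy enal F6, and acetylation (Ac2O, pyridine) the acetoxy enal F7. Allylboration with (−)-B-allyldiisopinocampheylborane should give the (9S)-homoallylic alcohol F8, and acryloyl chloride/Et3N the acrylate F9. Ring-closing metathesis with RuCl2(PCy3)2(=CHPh) and Ti(OiPr)4, which engages only the two terminal alkenes, closes the lactone to 23.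

3. Step 5 (dithiane alkylation). The ambident allyl anion may attack through its γ-carbon, and it may act as a base at the propargylic CH2 and isomerise the epoxide to an enynol. Fallback, setting out from epoxide 6 and returning at enone 13, with the C6'–C7' bond made separately: 2-lithio-1,3-dithiane (n-BuLi, THF, −30 °C), which has no γ-position, should open 6 to the dithianyl alcohol F10. TBSOTf/2,6-lutidine should give the silyl ether F11, and MeI/CaCO3 in aqueous MeCN the β-silyloxy aldehyde F12. Addition of the (E)-styrylzinc reagent made from phenylacetylene with Cp2Zr(H)Cl and then Me2Zn should give the allylic alcohol F13 as a C6' epimer mixture, and Dess–Martin oxidation converges both epimers on 13.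

**Further compounds**

F1 | step 12 | (1E,3S,5R,9S)-5-[(tert-butyldimethylsilyl)oxy]-9-hydroxy-1-phenyldodeca-1,11-dien-7-yn-3-yl acetate | C=CC[C@H](O)C#CC[C@@H](O[Si](C)(C)C(C)(C)C)C[C@H](OC(C)=O)/C=C/c1ccccc1
F2 | step 12 | (1E,3S,5R,9S)-3-acetoxy-5-[(tert-butyldimethylsilyl)oxy]-1-phenyldodeca-1,11-dien-7-yn-9-yl prop-2-enoate | C=CC[C@H](OC(=O)C=C)C#CC[C@@H](O[Si](C)(C)C(C)(C)C)C[C@H](OC(C)=O)/C=C/c1ccccc1
F3 | step 12 | (1E,3S,5R)-5-[(tert-butyldimethylsilyl)oxy]-9-[(2S)-6-oxo-3,6-dihydro-2H-pyran-2-yl]-1-phenylnon-1-en-7-yn-3-yl acetate | O=C1C=CC[C@@H](C#CC[C@@H](O[Si](C)(C)C(C)(C)C)C[C@H](OC(C)=O)/C=C/c2ccccc2)O1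
F4 | step 12 | (1E,3S,5S,7Z)-5-[(tert-butyldimethylsilyl)oxy]-8-[(2S)-6-oxo-3,6-dihydro-2H-pyran-2-yl]-1-phenyl-7-(triethoxysilyl)octa-1,7-dien-3-yl acetate | O=C1C=CC[C@@H](/C=C(\[Si](OCC)(OCC)OCC)C[C@@H](O[Si](C)(C)C(C)(C)C)C[C@H](OC(C)=O)/C=C/c2ccccc2)O1
F5 | step 13 | (2E,5R,7S,8E)-5-[(tert-butyldimethylsilyl)oxy]-9-phenylnona-2,8-diene-1,7-diol | OC/C=C/C[C@@H](O[Si](C)(C)C(C)(C)C)C[C@H](O)/C=C/c1ccccc1
F6 | step 13 | (2E,5R,7S,8E)-5-[(tert-butyldimethylsilyl)oxy]-7-hydroxy-9-phenylnona-2,8-dienal | O=C/C=C/C[C@@H](O[Si](C)(C)C(C)(C)C)C[C@H](O)/C=C/c1ccccc1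
F7 | step 13 | (1E,3S,5R,7E)-5-[(tert-butyldimethylsilyl)oxy]-9-oxo-1-phenylnona-1,7-dien-3-yl acetate | O=C/C=C/C[C@@H](O[Si](C)(C)C(C)(C)C)C[C@H](OC(C)=O)/C=C/c1ccccc1
F8 | step 13 | (1E,3S,5R,7E,9S)-5-[(tert-butyldimethylsilyl)oxy]-9-hydroxy-1-phenyldodeca-1,7,11-trien-3-yl acetate | C=CC[C@H](O)/C=C/C[C@@H](O[Si](C)(C)C(C)(C)C)C[C@H](OC(C)=O)/C=C/c1ccccc1
F9 | step 13 | (1E,3S,5R,7E,9S)-3-acetoxy-5-[(tert-butyldimethylsilyl)oxy]-1-phenyldodeca-1,7,11-trien-9-yl prop-2-enoate | C=CC[C@H](OC(=O)C=C)/C=C/C[C@@H](O[Si](C)(C)C(C)(C)C)C[C@H](OC(C)=O)/C=C/c1ccccc1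
F10 | step 5 | (2R)-1-(1,3-dithian-2-yl)-6-[(4-methoxybenzyl)oxy]hex-4-yn-2-ol | COc1ccc(COCC#CC[C@@H](O)CC2SCCCS2)cc1
F11 | step 5 | tert-butyl{[(2R)-1-(1,3-dithian-2-yl)-6-[(4-methoxybenzyl)oxy]hex-4-yn-2-yl]oxy}dimethylsilane | COc1ccc(COCC#CC[C@@H](O[Si](C)(C)C(C)(C)C)CC2SCCCS2)cc1
F12 | step 5 | (3R)-3-[(tert-butyldimethylsilyl)oxy]-7-[(4-methoxybenzyl)oxy]hept-5-ynal | COc1ccc(COCC#CC[C@@H](O[Si](C)(C)C(C)(C)C)CC=O)cc1
F13 | step 5 | (1E,5R)-5-[(tert-butyldimethylsilyl)oxy]-9-[(4-methoxybenzyl)oxy]-1-phenylnon-1-en-7-yn-3-ol (C3 epimer mixture) | COc1ccc(COCC#CC[C@@H](O[Si](C)(C)C(C)(C)C)CC(O)/C=C/c2ccccc2)cc1
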